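**Retrosynthetic overview**
- Ring A becomes an aryl cation equivalent: (diacetoxyiodo)benzene (1) + 2,4-dibromoanisole (2), via iodane 3, give iodonium triflate 4 by C–H iodanation ortho to OMe.
- Key disconnection, the diaryl ether C–O bond: the ring B phenoxide of 5-bromosalicylaldehyde (5) attacks the OMe-flanked, normally nucleophilic ring A carbon of 4, giving aldehyde 6.
- The ring B hydroxyl is traced back to the formyl group of 6 (Baeyer–Villiger, formate 7), giving target 8.
- Rings: both benzene rings are bought intact; no ring is formed.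

Assumption: the target has no stereocentre and is achiral, so the route delivers the single constitutional isomer drawn and needs no stereocontrol.

**Route**

Step 1
Reactants: 1 (diacetoxyiodo)benzene; 2 2,4-dibromoanisole (2,4-dibromo-1-methoxybenzene)
Product: 4 (3,5-dibromo-2-methoxyphenyl)(phenyl)iodonium triflate, via acetoxy(phenyl)iodanyl triflate 3 (not isolated)
Conditions: TfOH (2 equiv), CH2Cl2, 0 °C to rt, 1 h; then 2, 0 °C to 40 °C, 12 h; Et2O trituration
Reagents that add atoms: triflic acid (TfOH), OS(=O)(=O)C(F)(F)F
Why: Electrophilic aromatic iodanation (SEAr with a TfOH-activated trivalent iodine reagent): iodane 3 attacks 2 at C6, the only position activated by the methoxy group (its para and other ortho positions carry Br), so the normally nucleophilic ring A carbon ends up bonded to a hypervalent-iodine leaving group and becomes an aryl cation equivalent.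

Step 2
Reactants: 4 (3,5-dibromo-2-methoxyphenyl)(phenyl)iodonium triflate; 5 5-bromo-2-hydroxybenzaldehyde (5-bromosalicylaldehyde)
Product: 6 5-bromo-2-(3,5-dibromo-2-methoxyphenoxy)benzaldehyde
Conditions: 5, t-BuOK (1.0 equiv), THF, 0 °C, 15 min; then 4 (1.1 equiv), rt to 40 °C, 2–6 h
Reagents that add atoms: none
Why: Metal-free O-arylation of a phenoxide with a diaryliodonium salt (ligand exchange at trivalent iodine, then ligand coupling), in which the ortho-substituted, dibromo-deactivated ring A aryl should be transferred in preference to phenyl (ortho effect plus electronic preference) and the weakly basic pre-formed phenoxide avoids an aryne pathway.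

Step 3
Reactants: 6 5-bromo-2-(3,5-dibromo-2-methoxyphenoxy)benzaldehyde
Product: 8 5-bromo-2-(3,5-dibromo-2-methoxyphenoxy)phenol, via aryl formate 7 (not isolated)
Conditions: mCPBA (1.5 equiv), KH2PO4, CH2Cl2, rt, 16 h; then MeOH, cat. HCl, rt, 1 h
Reagents that add atoms: mCPBA (3-chloroperoxybenzoic acid), OOC(=O)c1cccc(Cl)c1
Why: Baeyer–Villiger oxidation of the aldehyde, in which the ring B aryl (made migratory by its ortho aryloxy oxygen) shifts to oxygen to give formate 7, followed by acid-catalysed methanolysis to the phenol; aryl bromides and both ethers are inert to these conditions.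

**Compound list**
1 | (diacetoxyiodo)benzene | CC(=O)OI(OC(C)=O)c1ccccc1 | starting material
2 | 2,4-dibromoanisole | COc1ccc(Br)cc1Br | starting material
3 | acetoxy(phenyl)iodanyl triflate | CC(=O)OI(OS(=O)(=O)C(F)(F)F)c1ccccc1 | intermediate
4 | (3,5-dibromo-2-methoxyphenyl)(phenyl)iodonium triflate | COc1c(Br)cc(Br)cc1[I+]c1ccccc1.[O-]S(=O)(=O)C(F)(F)F | intermediate
5 | 5-bromo-2-hydroxybenzaldehyde | O=Cc1cc(Br)ccc1O | starting material
6 | 5-bromo-2-(3,5-dibromo-2-methoxyphenoxy)benzaldehyde | COc1c(Br)cc(Br)cc1Oc1ccc(Br)cc1C=O | intermediate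
7 | 5-bromo-2-(3,5-dibromo-2-methoxyphenoxy)phenyl formate | COc1c(Br)cc(Br)cc1Oc1ccc(Br)cc1OC=O | intermediate
8 | 5-bromo-2-(3,5-dibromo-2-methoxyphenoxy)phenol | COc1c(Br)cc(Br)cc1Oc1ccc(Br)cc1O | target

**Step count**
Total steps: 3. Longest linear sequence: 3 (2 → 4 → 6 → 8).

**Steps most likely to fail, with fallbacks**

Step 1 (highest risk). Arene 2 carries two deactivating bromines, so the C–H iodanation may stall. The fallback sets out from 2 and installs the iodine first as an ordinary iodide. Electrophilic iodination (NIS, TfOH, MeCN, rt) at the same OMe-activated position gives 1,5-dibromo-3-iodo-2-methoxybenzene F1. Oxidation at iodine (mCPBA, TsOH·H2O, MeCN, 77 °C) gives the hydroxy(tosyloxy)iodoarene F2, which is not isolated. Trapping with 1,3,5-trimethoxybenzene gives (3,5-dibromo-2-methoxyphenyl)(2,4,6-trimethoxyphenyl)iodonium tosylate F3. F3 arylates the potassium phenoxide of 5 under the step 2 conditions, with the electron-rich trimethoxyphenyl group as a non-transferable dummy. The route is rejoined at 6. This fallback also removes the phenyl-versus-aryl selectivity question of step 2.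

Step 2. The formyl-chelated phenoxide of 5 is a weak nucleophile, so transfer may be slow, the aryl groups may scramble, or phenyl may be transferred. The fallback sets out from 4 and uses a more nucleophilic partner that already carries the ring B oxygen in protected form. Commercial 2-(benzyloxy)phenol is brominated para to the free hydroxyl (NBS, MeCN, 0 °C) to give 2-(benzyloxy)-4-bromophenol F4. Its potassium salt (t-BuOK, THF) is arylated by 4 at 40 °C to give 1-[2-(benzyloxy)-4-bromophenoxy]-3,5-dibromo-2-methoxybenzene F5. The benzyl ether is cleaved with BCl3 and pentamethylbenzene in CH2Cl2 at −78 °C; the aryl bromides and the methyl ether survive, and hydrogenolysis is avoided because it would debrominate. The route is rejoined at target 8, so step 3 is bypassed.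

Step 3. Hydride migration could give the benzoic acid instead of formate 7. The fallback sets out from 4 and replaces the formyl group by an acetyl group, which has no migrating hydrogen. Commercial 1-(5-bromo-2-hydroxyphenyl)ethanone is deprotonated (t-BuOK, THF) and arylated by 4 to give 1-[5-bromo-2-(3,5-dibromo-2-methoxyphenoxy)phenyl]ethan-1-one F6. Baeyer–Villiger oxidation with trifluoroperacetic acid (urea·H2O2, trifluoroacetic anhydride, Na2HPO4, CH2Cl2, 0 °C to rt) proceeds with aryl migration to give 5-bromo-2-(3,5-dibromo-2-methoxyphenoxy)phenyl acetate F7. Methanolysis (K2CO3, MeOH, rt, then dilute HCl) rejoins the route at target 8.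

**Further compounds**
F1 | step 1 | 1,5-dibromo-3-iodo-2-methoxybenzene | COc1c(Br)cc(Br)cc1I
F2 | step 1 | 1,5-dibromo-3-[hydroxy(tosyloxy)iodanyl]-2-methoxybenzene | COc1c(Br)cc(Br)cc1I(O)OS(=O)(=O)c1ccc(C)cc1
F3 | step 1 | (3,5-dibromo-2-methoxyphenyl)(2,4,6-trimethoxyphenyl)iodonium 4-methylbenzenesulfonate | COc1cc(OC)c([I+]c2cc(Br)cc(Br)c2OC)c(OC)c1.Cc1ccc(cc1)S(=O)(=O)[O-]
F4 | step 2 | 2-(benzyloxy)-4-bromophenol | Oc1ccc(Br)cc1OCc1ccccc1
F5 | step 2 | 1-[2-(benzyloxy)-4-bromophenoxy]-3,5-dibromo-2-methoxybenzene | COc1c(Br)cc(Br)cc1Oc1ccc(Br)cc1OCc1ccccc1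
F6 | step 3 | 1-[5-bromo-2-(3,5-dibromo-2-methoxyphenoxy)phenyl]ethan-1-one | COc1c(Br)cc(Br)cc1Oc1ccc(Br)cc1C(C)=O
F7 | step 3 | 5-bromo-2-(3,5-dibromo-2-methoxyphenoxy)phenyl acetate | COc1c(Br)cc(Br)cc1Oc1ccc(Br)cc1OC(C)=O
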